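**Retrosynthetic overview**
- Target ⇒ its hepta-O-benzyl ether; the last step is a BCl3/pentamethylbenzene debenzylation that spares the caffeate alkene.
- ⇒ 2,3-cis 3-(caffeoyloxy)flavan-4-one by C4 deoxygenation (hydride, then ionic hydrogenolysis), as dihydroflavonol reductase and leucoanthocyanidin reductase do.
- ⇒ α-(caffeoyloxy)-2'-hydroxychalcone by a catalytic asymmetric, chalcone-isomerase-like 6-endo oxa-Michael closure with kinetic C3 protonation; this one ring-forming step sets C2 and C3 with the ester already in place.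
- Chalcone ⇒ phenacyl caffeate + ring B aldehyde (BF3 aldol condensation); phenacyl ester ⇒ α-bromoketone of the ring A acetophenone + protected caffeic acid.
- Ring order: rings A and B and the caffeoyl arene are bought; ring C (the pyran) is the only ring formed, in step 5.

Assumption: the SMILES is read as the (2R,3R)-2,3-cis flavan with an E caffeate; the three benzyl-protected building blocks are bought as such; the quinidine-derived catalyst is taken to give 2R, and its quinine-derived pseudoenantiomer is used if the first run shows the opposite.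

**Step 1**
Reactants: 1 3,4-bis(benzyloxy)benzaldehyde; 2 malonic acid
Product: 4 (E)-3-[3,4-bis(benzyloxy)phenyl]prop-2-enoic acid, via arylidenemalonic acid 3 (not isolated)
Conditions: pyridine, piperidine (cat.), 90 °C
Reagents that add atoms: none
Why: Knoevenagel–Doebner condensation, in which the arylidenemalonic acid loses CO2 in hot pyridine to give only the E cinnamic acid and the aryl benzyl ethers are inert.

**Step 2**
Reactants: 5 1-[2,4-bis(benzyloxy)-6-hydroxyphenyl]ethan-1-one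
Product: 6 1-[2,4-bis(benzyloxy)-6-hydroxyphenyl]-2-bromoethan-1-one
Conditions: CuBr2 (2.0 equiv), EtOAc–CHCl3 (1:1), reflux
Reagents that add atoms: CuBr2, Br[Cu]Br
Why: King–Ostrum α-bromination, in which bromine is delivered within the copper-bound enol of the chelated 2-hydroxyaryl ketone, favouring the CH3 group over the electron-rich ring, and two equivalents of CuBr2 stop at the monobromide.

**Step 3**
Reactants: 6 1-[2,4-bis(benzyloxy)-6-hydroxyphenyl]-2-bromoethan-1-one; 4 (E)-3-[3,4-bis(benzyloxy)phenyl]prop-2-enoic acid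
Product: 7 2-[2,4-bis(benzyloxy)-6-hydroxyphenyl]-2-oxoethyl (E)-3-[3,4-bis(benzyloxy)phenyl]prop-2-enoate
Conditions: KHCO3 (1.1 equiv), DMF, 0 °C → rt
Reagents that add atoms: none
Why: SN2 O-alkylation of the carboxylate by the phenacyl bromide (phenacyl ester formation); bicarbonate deprotonates the acid but not the hydrogen-bonded phenol, so closure to the benzofuran-3-one is avoided.

**Step 4**
Reactants: 7 2-[2,4-bis(benzyloxy)-6-hydroxyphenyl]-2-oxoethyl (E)-3-[3,4-bis(benzyloxy)phenyl]prop-2-enoate; 8 3,4,5-tris(benzyloxy)benzaldehyde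
Product: 10 (Z)-3-[2,4-bis(benzyloxy)-6-hydroxyphenyl]-3-oxo-1-[3,4,5-tris(benzyloxy)phenyl]prop-1-en-2-yl (E)-3-[3,4-bis(benzyloxy)phenyl]prop-2-enoate (the α-caffeoyloxy-2'-hydroxychalcone), via aldol adduct 9 (not isolated)
Conditions: BF3·OEt2 (1.5 equiv), 1,4-dioxane, rt; then pH 7 buffer, 0 °C
Reagents that add atoms: none
Why: BF3-mediated Claisen–Schmidt (aldol) condensation, in which boron coordination to the chelated 2-hydroxyaryl ketone acidifies the O-acylated CH2 and ties up the phenol so it cannot add to the new enone, the acidic medium spares both esters and the benzyl ethers, and loss of water from 9 gives the Z enol ester with the aryl group trans to the ketone.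

**Step 5**
Reactants: 10 (Z)-3-[2,4-bis(benzyloxy)-6-hydroxyphenyl]-3-oxo-1-[3,4,5-tris(benzyloxy)phenyl]prop-1-en-2-yl (E)-3-[3,4-bis(benzyloxy)phenyl]prop-2-enoate
Product: 12 (2R,3S)-5,7-bis(benzyloxy)-4-oxo-2-[3,4,5-tris(benzyloxy)phenyl]-3,4-dihydro-2H-chromen-3-yl (E)-3-[3,4-bis(benzyloxy)phenyl]prop-2-enoate (2,3-cis), via enol 11 (not isolated)
Conditions: bifunctional squaramide from 9-amino-9-deoxy-epi-quinidine and 3,5-bis(trifluoromethyl)aniline (10 mol %), toluene, 4 Å MS, −40 °C; at full conversion cold filtration through AcOH-washed silica, product used at once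
Reagents that add atoms: none
Why: Proposed new method: the squaramide N–H pair binds the ketone and enol-ester carbonyls of 10 while the quinuclidine deprotonates the 2'-OH, so the phenoxide adds 6-endo to one face of the enone β-carbon (sets C2 as R; intramolecular oxa-Michael addition, the laboratory counterpart of chalcone isomerase), and the ammonium then protonates the C3–C4 enol(ate) 11 on the face anti to the pseudoaxial C2 aryl group so that H3 ends up cis to H2 (sets C3, 2,3-cis, under kinetic control, which is why the run is cold, apolar and quenched with acid before the more stable trans isomer can form); the closest known reaction type is the bifunctional thiourea- or squaramide-catalysed asymmetric intramolecular oxa-Michael cyclisation of 2'-hydroxychalcones to flavanones, together with the base-mediated cyclisation of α-alkoxy-2'-hydroxychalcones to 3-alkoxyflavanones.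

**Step 6**
Reactants: 12 (2R,3S)-5,7-bis(benzyloxy)-4-oxo-2-[3,4,5-tris(benzyloxy)phenyl]-3,4-dihydro-2H-chromen-3-yl (E)-3-[3,4-bis(benzyloxy)phenyl]prop-2-enoate
Product: 14 (2R,3R)-5,7-bis(benzyloxy)-2-[3,4,5-tris(benzyloxy)phenyl]-3,4-dihydro-2H-chromen-3-yl (E)-3-[3,4-bis(benzyloxy)phenyl]prop-2-enoate, via flavan-4-ol 13 (not isolated)
Conditions: NaBH4, CeCl3·7H2O, CH2Cl2–MeOH (4:1), −40 °C; then Et3SiH (5 equiv), TFA (15 equiv), same flask, −40 → 0 °C
Reagents that add atoms: none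
Why: Luche reduction of the activated α-acyloxy ketone outruns C3 enolisation and acyl shift at −40 °C, and the benzylic alcohol 13 then ionises in TFA to a cation stabilised by the 5- and 7-benzyloxy groups that Et3SiH reduces at C4 (ionic hydrogenation, the counterpart of dihydroflavonol 4-reductase followed by leucoanthocyanidin reductase); C2 and C3 are untouched, and the C3 descriptor changes from S to R only because the CIP priority of C4 drops.

**Step 7**
Reactants: 14 (2R,3R)-5,7-bis(benzyloxy)-2-[3,4,5-tris(benzyloxy)phenyl]-3,4-dihydro-2H-chromen-3-yl (E)-3-[3,4-bis(benzyloxy)phenyl]prop-2-enoate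
Product: 15 (2R,3R)-5,7-dihydroxy-2-(3,4,5-trihydroxyphenyl)-3,4-dihydro-2H-chromen-3-yl (E)-3-(3,4-dihydroxyphenyl)prop-2-enoate (epigallocatechin 3-O-caffeate)
Conditions: BCl3 (1 M in CH2Cl2, 15 equiv), pentamethylbenzene (25 equiv), CH2Cl2, −78 °C; MeOH quench at −78 °C
Reagents that add atoms: none
Why: Lewis-acid debenzylation of aryl benzyl ethers with pentamethylbenzene as a non-basic benzyl cation scavenger works at −78 °C and leaves the cinnamate alkene, the secondary ester and the benzylic C2–O bond alone, so no stereocentre is touched (hydrogenolysis is ruled out by the caffeate alkene).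

**Compound list**
1 | 3,4-bis(benzyloxy)benzaldehyde | O=Cc1ccc(OCc2ccccc2)c(OCc2ccccc2)c1 | starting material
2 | malonic acid | OC(=O)CC(=O)O | starting material
3 | 2-[3,4-bis(benzyloxy)benzylidene]malonic acid | OC(=O)C(=Cc1ccc(OCc2ccccc2)c(OCc2ccccc2)c1)C(=O)O | intermediate
4 | (E)-3-[3,4-bis(benzyloxy)phenyl]prop-2-enoic acid | OC(=O)/C=C/c1ccc(OCc2ccccc2)c(OCc2ccccc2)c1 | intermediate
5 | 1-[2,4-bis(benzyloxy)-6-hydroxyphenyl]ethan-1-one | CC(=O)c1c(O)cc(OCc2ccccc2)cc1OCc1ccccc1 | starting material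
6 | 1-[2,4-bis(benzyloxy)-6-hydroxyphenyl]-2-bromoethan-1-one | BrCC(=O)c1c(O)cc(OCc2ccccc2)cc1OCc1ccccc1 | intermediate
7 | 2-[2,4-bis(benzyloxy)-6-hydroxyphenyl]-2-oxoethyl (E)-3-[3,4-bis(benzyloxy)phenyl]prop-2-enoate | O=C(/C=C/c1ccc(OCc2ccccc2)c(OCc2ccccc2)c1)OCC(=O)c1c(O)cc(OCc2ccccc2)cc1OCc1ccccc1 | intermediate
8 | 3,4,5-tris(benzyloxy)benzaldehyde | O=Cc1cc(OCc2ccccc2)c(OCc2ccccc2)c(OCc2ccccc2)c1 | starting material
9 | 1-[2,4-bis(benzyloxy)-6-hydroxyphenyl]-3-hydroxy-1-oxo-3-[3,4,5-tris(benzyloxy)phenyl]propan-2-yl (E)-3-[3,4-bis(benzyloxy)phenyl]prop-2-enoate (aldol adduct, racemic, both diastereomers) | O=C(/C=C/c1ccc(OCc2ccccc2)c(OCc2ccccc2)c1)OC(C(O)c1cc(OCc2ccccc2)c(OCc2ccccc2)c(OCc2ccccc2)c1)C(=O)c1c(O)cc(OCc2ccccc2)cc1OCc1ccccc1 | intermediate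
10 | (Z)-3-[2,4-bis(benzyloxy)-6-hydroxyphenyl]-3-oxo-1-[3,4,5-tris(benzyloxy)phenyl]prop-1-en-2-yl (E)-3-[3,4-bis(benzyloxy)phenyl]prop-2-enoate | O=C(/C=C/c1ccc(OCc2ccccc2)c(OCc2ccccc2)c1)O/C(=C\c1cc(OCc2ccccc2)c(OCc2ccccc2)c(OCc2ccccc2)c1)C(=O)c1c(O)cc(OCc2ccccc2)cc1OCc1ccccc1 | intermediate
11 | (2R)-5,7-bis(benzyloxy)-4-hydroxy-2-[3,4,5-tris(benzyloxy)phenyl]-2H-chromen-3-yl (E)-3-[3,4-bis(benzyloxy)phenyl]prop-2-enoate (C3–C4 enol, present as its ammonium enolate) | O=C(/C=C/c1ccc(OCc2ccccc2)c(OCc2ccccc2)c1)OC1=C(O)c2c(OCc3ccccc3)cc(OCc3ccccc3)cc2O[C@@H]1c1cc(OCc2ccccc2)c(OCc2ccccc2)c(OCc2ccccc2)c1 | intermediate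
12 | (2R,3S)-5,7-bis(benzyloxy)-4-oxo-2-[3,4,5-tris(benzyloxy)phenyl]-3,4-dihydro-2H-chromen-3-yl (E)-3-[3,4-bis(benzyloxy)phenyl]prop-2-enoate (2,3-cis) | O=C(/C=C/c1ccc(OCc2ccccc2)c(OCc2ccccc2)c1)O[C@@H]1C(=O)c2c(OCc3ccccc3)cc(OCc3ccccc3)cc2O[C@@H]1c1cc(OCc2ccccc2)c(OCc2ccccc2)c(OCc2ccccc2)c1 | intermediate
13 | (2R,3R)-5,7-bis(benzyloxy)-4-hydroxy-2-[3,4,5-tris(benzyloxy)phenyl]-3,4-dihydro-2H-chromen-3-yl (E)-3-[3,4-bis(benzyloxy)phenyl]prop-2-enoate (2,3-cis, both C4 epimers) | O=C(/C=C/c1ccc(OCc2ccccc2)c(OCc2ccccc2)c1)O[C@@H]1C(O)c2c(OCc3ccccc3)cc(OCc3ccccc3)cc2O[C@@H]1c1cc(OCc2ccccc2)c(OCc2ccccc2)c(OCc2ccccc2)c1 | intermediate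
14 | (2R,3R)-5,7-bis(benzyloxy)-2-[3,4,5-tris(benzyloxy)phenyl]-3,4-dihydro-2H-chromen-3-yl (E)-3-[3,4-bis(benzyloxy)phenyl]prop-2-enoate | O=C(/C=C/c1ccc(OCc2ccccc2)c(OCc2ccccc2)c1)O[C@@H]1Cc2c(OCc3ccccc3)cc(OCc3ccccc3)cc2O[C@@H]1c1cc(OCc2ccccc2)c(OCc2ccccc2)c(OCc2ccccc2)c1 | intermediate
15 | epigallocatechin 3-O-caffeate, (2R,3R)-5,7-dihydroxy-2-(3,4,5-trihydroxyphenyl)-3,4-dihydro-2H-chromen-3-yl (E)-3-(3,4-dihydroxyphenyl)prop-2-enoate | O=C(/C=C/c1ccc(O)c(O)c1)O[C@@H]1Cc2c(O)cc(O)cc2O[C@@H]1c1cc(O)c(O)c(O)c1 | target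

**Step count**
Total steps: 7. Longest linear sequence: 6 (5 → 6 → 7 → 10 → 12 → 14 → 15); step 1 is a one-step side branch.

**Three steps most likely to fail**

Step 5 is the largest risk. The cis isomer is the kinetic product and can drift to trans through C3 enolisation or ring opening. The enantioselectivity on an α-acyloxy chalcone is untested. The catalyst amine could also attack the enol ester. The fallback moves the stereochemistry from the ring closure to a late reduction of a flat ring, as anthocyanidin reductase does. It sets out from 10. Et3N (cat., CH2Cl2, rt) closes ring C without control to the racemic 2,3-trans 3-acyloxyflavanone F1. NaBH4/CeCl3·7H2O, then TsOH (cat., toluene, 50 °C), reduce and dehydrate it to the racemic 2H-chromen-3-yl ester F2. Ph3C+ BF4− (CH2Cl2, 0 °C) removes the C2 hydride to give the flavylium tetrafluoroborate F3, the hepta-O-benzyl ether of delphinidin 3-O-caffeate. F3 is reduced with Hantzsch ester (2.2 equiv) and (R)-3,3'-bis(2,4,6-triisopropylphenyl)-1,1'-binaphthyl-2,2'-diyl hydrogen phosphate (10 mol %) in CH2Cl2 at −30 °C. The first hydride goes to C4, the chiral acid protonates C3 of the 4H-chromene enantioselectively, and the second hydride adds to the C2 oxocarbenium anti to the acyloxy group. This gives the 2,3-cis compound and comes back to the route at 14, replacing steps 5 and 6.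

Step 4 is the second risk. The acid condensation of an α-acyloxy ketone may stall at the aldol stage, or the product may cyclise early to racemic flavanone. The fallback replaces the one-pot acid condensation by a directed enolate aldol followed by a separate elimination. It sets out from 7 and 8. Enolisation of 7 with c-Hex2BCl (2.2 equiv) and Et3N in CH2Cl2 at −78 °C and addition of 8 give the aldol adduct 9, which is isolated. MsCl/Et3N at −20 °C converts it to the β-mesylate F4. DBU (0 °C) then eliminates by E1cB, and the fallback comes back to the route at 10.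

Step 6 is the third risk. The cis α-acyloxy ketone may epimerise or shift its acyl group under hydride, and the cationic deoxygenation may attack the benzyl ethers or the C2–O bond. The fallback replaces the cationic deoxygenation by a radical one. It sets out from 12. Luche reduction as before gives 13, which is now isolated. 1,1'-Thiocarbonyldiimidazole (DMAP cat., CH2Cl2, rt) gives the 4-O-(imidazol-1-ylthiocarbonyl) derivative F5. Bu3SnH with AIBN in toluene at 80 °C (Barton–McCombie deoxygenation through the benzylic C4 radical) comes back to the route at 14.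

**Further compounds**
F1 | step 5 | racemic 2,3-trans 5,7-bis(benzyloxy)-4-oxo-2-[3,4,5-tris(benzyloxy)phenyl]-3,4-dihydro-2H-chromen-3-yl (E)-3-[3,4-bis(benzyloxy)phenyl]prop-2-enoate (the 2R,3R enantiomer is drawn) | O=C(/C=C/c1ccc(OCc2ccccc2)c(OCc2ccccc2)c1)O[C@H]1C(=O)c2c(OCc3ccccc3)cc(OCc3ccccc3)cc2O[C@@H]1c1cc(OCc2ccccc2)c(OCc2ccccc2)c(OCc2ccccc2)c1
F2 | step 5 | racemic 5,7-bis(benzyloxy)-2-[3,4,5-tris(benzyloxy)phenyl]-2H-chromen-3-yl (E)-3-[3,4-bis(benzyloxy)phenyl]prop-2-enoate | O=C(/C=C/c1ccc(OCc2ccccc2)c(OCc2ccccc2)c1)OC1=Cc2c(OCc3ccccc3)cc(OCc3ccccc3)cc2OC1c1cc(OCc2ccccc2)c(OCc2ccccc2)c(OCc2ccccc2)c1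
F3 | step 5 | 5,7-bis(benzyloxy)-3-{[(E)-3-[3,4-bis(benzyloxy)phenyl]prop-2-enoyl]oxy}-2-[3,4,5-tris(benzyloxy)phenyl]chromenylium tetrafluoroborate | O=C(/C=C/c1ccc(OCc2ccccc2)c(OCc2ccccc2)c1)Oc1cc2c(OCc3ccccc3)cc(OCc3ccccc3)cc2[o+]c1-c1cc(OCc2ccccc2)c(OCc2ccccc2)c(OCc2ccccc2)c1.F[B-](F)(F)F
F4 | step 4 | 1-[2,4-bis(benzyloxy)-6-hydroxyphenyl]-3-(methanesulfonyloxy)-1-oxo-3-[3,4,5-tris(benzyloxy)phenyl]propan-2-yl (E)-3-[3,4-bis(benzyloxy)phenyl]prop-2-enoate (racemic, both diastereomers) | O=C(/C=C/c1ccc(OCc2ccccc2)c(OCc2ccccc2)c1)OC(C(OS(C)(=O)=O)c1cc(OCc2ccccc2)c(OCc2ccccc2)c(OCc2ccccc2)c1)C(=O)c1c(O)cc(OCc2ccccc2)cc1OCc1ccccc1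
F5 | step 6 | 4-O-(imidazol-1-ylthiocarbonyl) derivative of 13 (2,3-cis, both C4 epimers) | O=C(/C=C/c1ccc(OCc2ccccc2)c(OCc2ccccc2)c1)O[C@@H]1C(OC(=S)n2ccnc2)c2c(OCc3ccccc3)cc(OCc3ccccc3)cc2O[C@@H]1c1cc(OCc2ccccc2)c(OCc2ccccc2)c(OCc2ccccc2)c1
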